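## Retrosynthetic overview

1. Target 38 comes from lipase-controlled myristoylation of triol 36. The enal of 36 comes from Br/Li exchange and formylation of alkenyl bromide 33. Bromide 33 comes from a B-alkyl Suzuki union of the ring vinyl group of 21 with alkenyl iodide 31, whose carbinol centre is set by CBS reduction.
2. The tetrasubstituted enal is grown on ring ketone 19 through gem-dibromoalkene 20. The less hindered bromine (cis to the ring CH2) becomes CH3, and the bromine cis to the ring stereocentre becomes CHO.
3. The only ring, the cyclohexane, is closed in one operation from acyclic nitro allylboronate 12 and but-3-en-2-one (13). A nitro-Michael addition joins the future sp2 ring carbon to the ring CH2. An intramolecular allylboration joins the carbinol carbon to the quaternary carbon.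
4. Enabling feature: the ring segment CH2-CH2-C(OH)(CH3) is a but-3-en-2-one unit. Its carbinol carbon is adjacent to the quaternary ring carbon C(CH3)(CH2CH2R), which is a homoallylic alcohol pattern once the side chain is cut back to vinyl. It is also 1,4 to the sp2 ring carbon, which is a gamma-nitro ketone pattern once that carbon is taken to the nitro (masked ketone) level.
5. One ring stereocentre (the CH bearing the oxypropyl chain) is set by rhodium catalysis in 10 and relays the other two in the key step.

Key step: step 8

Assumption: the sense of induction in step 5 is assigned by analogy with aryl transfer to (E)-nitroalkenes; if it proves opposite, the enantiomeric diene ligand is used.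

## Route

Step 1
Reactants: 1 but-2-yn-1-ol
Product: 3 (Z)-3-iodobut-2-en-1-ol, via cyclic alkenylalanate 2 (not isolated)
Conditions: NaAlH2(OCH2CH2OMe)2, Et2O, 0 °C to rt; then I2, THF, -78 °C
Reagents that add atoms: iodine, II
Why: Hydroxyl-directed trans-hydroalumination of the propargylic alcohol places aluminium on the distal carbon cis to CH2O in a five-membered alanate, and iodinolysis with retention should give the Z iodide.

Step 2
Reactants: 3 (Z)-3-iodobut-2-en-1-ol
Product: 4 3-(4,4,5,5-tetramethyl-1,3,2-dioxaborolan-2-yl)but-2-en-1-ol (boron cis to CH2OH)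
Conditions: B2pin2, PdCl2(PPh3)2 (3 mol%), PPh3, KOPh, toluene, 50 °C
Reagents that add atoms: bis(pinacolato)diboron, CC1(C)OB(OC1(C)C)B1OC(C)(C)C(C)(C)O1
Why: Miyaura borylation of an alkenyl iodide proceeds with retention of the double-bond geometry, so boron should stay cis to CH2OH.

Step 3
Reactants: 5 4-(tert-butyldimethylsilyloxy)butanal; 6 nitromethane
Product: 7 rac-5-(tert-butyldimethylsilyloxy)-1-nitropentan-2-ol
Conditions: KOt-Bu (10 mol%), THF/t-BuOH, 0 °C
Reagents that add atoms: none
Why: Henry (nitroaldol) addition of nitromethane to an unhindered aliphatic aldehyde under catalytic base; the carbinol centre is removed in the next step.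

Step 4
Reactants: 7 rac-5-(tert-butyldimethylsilyloxy)-1-nitropentan-2-ol
Product: 9 (E)-tert-butyldimethyl[(5-nitropent-4-en-1-yl)oxy]silane, via mesylate 8 (not isolated)
Conditions: MsCl, Et3N (2.2 equiv), CH2Cl2, -10 to 0 °C
Reagents that add atoms: none
Why: Mesylation followed by E1cB elimination of the beta-nitro mesylate should give the thermodynamically preferred E nitroalkene.

Step 5
Reactants: 4 alkenylboronate; 9 (E)-nitroalkene
Product: 10 (2Z,4R)-7-(tert-butyldimethylsilyloxy)-3-methyl-4-(nitromethyl)hept-2-en-1-ol
Conditions: [RhCl(C2H4)2]2 (2.5 mol%), (R,R)-2,5-diphenylbicyclo[2.2.2]octa-2,5-diene (5.5 mol%), KOH (20 mol%), dioxane/H2O 10:1, 40 °C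
Reagents that add atoms: none
Why: Hayashi-Miyaura type rhodium-catalysed asymmetric 1,4-addition of an alkenylboron reagent to a nitroalkene, in which the chiral diene differentiates the faces of the nitroalkene and sets the ring-fragment stereocentre while the alkenyl group is transferred with retention of its geometry.

Step 6
Reactants: 10 nitro allylic alcohol
Product: 11 tert-butyl{[(4R,5Z)-7-chloro-5-methyl-4-(nitromethyl)hept-5-en-1-yl]oxy}dimethylsilane
Conditions: NCS, Me2S, CH2Cl2, -20 to 0 °C
Reagents that add atoms: N-chlorosuccinimide, O=C1CCC(=O)N1Cl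
Why: Corey-Kim chlorination displaces an alkoxysulfonium ion by SN2 under neutral conditions, so neither allylic transposition, Z/E scrambling nor reaction of the primary nitroalkane is expected.

Step 7
Reactants: 11 allylic chloride
Product: 12 tert-butyldimethyl{[(4R,5Z)-5-methyl-4-(nitromethyl)-7-(4,4,5,5-tetramethyl-1,3,2-dioxaborolan-2-yl)hept-5-en-1-yl]oxy}silane
Conditions: B2pin2 (1.1 equiv), Pd2(dba)3 (1 mol%), THF, 60 °C
Reagents that add atoms: bis(pinacolato)diboron, CC1(C)OB(OC1(C)C)B1OC(C)(C)C(C)(C)O1
Why: Palladium-catalysed borylation of an allylic chloride delivers boron to the unsubstituted allyl terminus; syn/anti exchange would need a sigma bond at the fully substituted terminus, so the Z geometry should be kept, and the absence of base keeps the nitroalkane silent.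

Step 8
Reactants: 12 (Z)-allylboronate nitroalkane; 13 but-3-en-2-one
Product: 16 (1S,2R,3R)-3-[3-(tert-butyldimethylsilyloxy)propyl]-1,2-dimethyl-4-nitro-2-vinylcyclohexan-1-ol (epimers at the nitro carbon), via nitro ketone 14 (not isolated), via cyclic pinacol borate 15 (not isolated)
Conditions: 13 (1.05 equiv), DBU (10 mol%), toluene, 0 °C to rt; then 80 °C; aq. NH4Cl work-up
Reagents that add atoms: none
Why: DBU forms the nitronate of 12, which adds to the terminal carbon of the enone (nitro-Michael reaction) and after proton transfer gives gamma-nitro ketone 14, whose free methyl ketone is tethered to the allylboronate. On warming, boron binds the ketone oxygen and the allyl unit is transferred through a closed chair (Zimmerman-Traxler) transition state; the closest known types are intramolecular allylboration and the addition of gamma,gamma-disubstituted allylboron reagents to ketones, and the cyclohexane closes 6-exo-trig at the carbonyl carbon, with bond formation at the fully substituted alkene carbon and allylic transposition to a vinyl group. Because the tether occupies the Z position of the alkene it is axial in the six-membered transition state, so the ketone must place its own tether arm equatorial and its methyl axial, which fixes hydroxyl cis to vinyl and methyl cis to methyl at the two new adjacent centres. The alkene face is chosen by the existing stereocentre: A(1,3) strain holds its C-H in the alkene plane toward CH2B, the nitro-bearing arm brings the ketone to one face only, and the silyloxypropyl chain ends equatorial and cis to the new quaternary methyl (its axial alternative would be 1,3-diaxial to the boron-bound oxygen). The nitro-bearing carbon epimerises freely under DBU and is erased in step 10, so its configuration does not matter. Chemoselectivity rests on the soft nitronate attacking only the enone terminus, on the pinacol allylboronate being inert to base, to the enone and to intermolecular ketones so that it reacts only with the tethered carbonyl, and on near-stoichiometric enone limiting a second Michael addition.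

Step 9
Reactants: 16 nitrocyclohexanol
Product: 17 triethylsilyl ether of 16
Conditions: TESOTf, 2,6-lutidine, CH2Cl2, -78 to 0 °C
Reagents that add atoms: triethylsilyl trifluoromethanesulfonate, CC[Si](CC)(CC)OS(=O)(=O)C(F)(F)F
Why: Silyl triflate with lutidine is the standard silylation of a hindered tertiary alcohol and is too weakly basic to silylate the nitro group.

Step 10
Reactants: 17 silylated nitrocyclohexane
Product: 19 (2R,3R,4S)-2-[3-(tert-butyldimethylsilyloxy)propyl]-3,4-dimethyl-4-(triethylsilyloxy)-3-vinylcyclohexan-1-one, via sodium nitronate 18 (not isolated)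
Conditions: NaOMe, MeOH, 0 °C; then aq. TiCl3, NH4OAc buffer, rt
Reagents that add atoms: water, O
Why: Reductive Nef reaction, in which trivalent titanium reduces the nitronate to the imine that hydrolyses in the buffer; the alpha stereocentre should stay with the chain equatorial, because the axial epimer would be 1,3-diaxial to the silyloxy group.

Step 11
Reactants: 19 ring ketone
Product: 20 (dibromomethylidene)cyclohexane derived from 19
Conditions: CBr4 (4 equiv), PPh3 (8 equiv), toluene, 0 to 80 °C
Reagents that add atoms: carbon tetrabromide, BrC(Br)(Br)Br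
Why: Ramirez dibromoolefination with the non-basic ylide Ph3P=CBr2 converts the ketone to the gem-dibromoalkene without enolising the adjacent stereocentre.

Step 12
Reactants: 20 gem-dibromoalkene
Product: 21 (Z)-(1-bromoethylidene)cyclohexane (CH3 cis to the ring CH2; Br cis to the ring CH stereocentre)
Conditions: MeZnCl (1.2 equiv), PdCl2(DPEphos) (5 mol%), THF, 0 °C to rt
Reagents that add atoms: methylzinc chloride, C[Zn]Cl
Why: Site-selective Negishi monoalkylation of a 1,1-dibromoalkene, in which oxidative addition occurs at the less hindered C-Br bond (here the one cis to the ring CH2 and remote from the branched stereocentre), so the alkene geometry is set by steric differentiation.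

Step 13
Reactants: 22 prop-2-yn-1-ol
Product: 24 (E)-3-iodo-2-methylprop-2-en-1-ol, via alkenylalane 23 (not isolated)
Conditions: AlMe3 (3 equiv), Cp2ZrCl2 (25 mol%), CH2Cl2, 0 °C to rt; then I2, THF, -30 °C
Reagents that add atoms: trimethylaluminium, C[Al](C)C; iodine, II
Why: Zirconium-catalysed syn-carboalumination of the terminal alkyne followed by iodinolysis with retention should give the E iodide with methyl on the internal carbon.

Step 14
Reactants: 24 (E)-3-iodo-2-methylprop-2-en-1-ol
Product: 25 (E)-3-iodo-2-methylprop-2-enal
Conditions: MnO2 (excess), CH2Cl2, rt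
Reagents that add atoms: none
Why: Manganese dioxide oxidises the allylic alcohol chemoselectively to the enal without touching the alkenyl iodide or its geometry.

Step 15
Reactants: 25 (E)-3-iodo-2-methylprop-2-enal; 26 geranyl chloride
Product: 28 rac-(1E,5E)-1-iodo-2,6,10-trimethylundeca-1,5,9-trien-3-ol, via geranylbarium chloride 27 (not isolated)
Conditions: BaI2, lithium biphenylide (2 equiv), THF, rt; 26, -78 °C; then 25, -78 °C
Reagents that add atoms: none
Why: Allylbarium reagents add to aldehydes at the alpha carbon with retention of the E geometry at -78 °C, which gives the linear adduct instead of the branched one.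

Step 16
Reactants: 28 racemic allylic alcohol
Product: 29 (1E,5E)-1-iodo-2,6,10-trimethylundeca-1,5,9-trien-3-one
Conditions: Dess-Martin periodinane, CH2Cl2, 0 °C
Reagents that add atoms: none
Why: Dess-Martin oxidation works under neutral, non-enolising conditions, so the skipped alkene should not move into conjugation.

Step 17
Reactants: 29 dienone
Product: 30 (3R,1E,5E)-1-iodo-2,6,10-trimethylundeca-1,5,9-trien-3-ol
Conditions: (S)-2-methyl-CBS-oxazaborolidine (20 mol%), catecholborane (1.5 equiv), toluene, -78 °C; aq. work-up
Reagents that add atoms: none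
Why: Corey-Bakshi-Shibata reduction, in which the alpha-methyl-beta-iodovinyl group acts as the large substituent so that the (S)-catalyst should deliver hydride to give the R carbinol.

Step 18
Reactants: 30 (R)-allylic alcohol
Product: 31 tert-butyldimethylsilyl ether of 30
Conditions: TBSCl, imidazole, DMF, rt
Reagents that add atoms: tert-butyldimethylsilyl chloride, CC(C)(C)[Si](C)(C)Cl
Why: Standard silylation of a secondary alcohol that leaves the stereocentre and the alkenyl iodide untouched.

Step 19
Reactants: 21 alkenyl bromide bearing the ring vinyl group; 31 alkenyl iodide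
Product: 33 coupled tris-silyl ether alkenyl bromide, via B-alkyl-9-BBN borane 32 (not isolated)
Conditions: 9-BBN-H (1.5 equiv), THF, rt; then 31, PdCl2(dppf) (5 mol%), AsPh3, Cs2CO3, DMF/H2O, rt
Reagents that add atoms: none
Why: 9-BBN hydroborates only the monosubstituted vinyl group at its terminus, and the B-alkyl Suzuki-Miyaura coupling takes place at the alkenyl iodide with retention of E geometry far faster than at the tetrasubstituted alkenyl bromide.

Step 20
Reactants: 33 alkenyl bromide
Product: 35 tris-silylated enal, via alkenyllithium 34 (not isolated)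
Conditions: t-BuLi (2.2 equiv), Et2O, -78 °C; then DMF, -78 to 0 °C
Reagents that add atoms: N,N-dimethylformamide, CN(C)C=O
Why: Bromine-lithium exchange and formylation of the configurationally stable alkenyllithium both proceed with retention, so CHO should take the place of bromine cis to the ring stereocentre.

Step 21
Reactants: 35 tris-silylated enal
Product: 36 free triol (the target without its acyl group)
Conditions: HF·pyridine, pyridine, THF, 0 °C to rt
Reagents that add atoms: none
Why: Buffered fluoride cleaves the three silyl ethers while leaving the enal, the allylic carbinol and the tertiary alcohol intact.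

Step 22
Reactants: 36 triol; 37 vinyl tetradecanoate
Product: 38 target, CNP0171467.2
Conditions: Candida antarctica lipase B (immobilised), MTBE, 30 °C
Reagents that add atoms: none
Why: Lipase-catalysed irreversible transesterification with a vinyl ester should acylate only the unhindered primary alcohol, because the secondary carbinol flanked by two large groups and the tertiary alcohol are not accepted.

## Compound list

1 | but-2-yn-1-ol | CC#CCO | starting material
2 | sodium cyclic alkenylalanate (Al on the methyl-bearing carbon, O-bound) | CC1=CCO[Al-]1(OCCOC)OCCOC.[Na+] | intermediate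
3 | (Z)-3-iodobut-2-en-1-ol | C/C(I)=C/CO | intermediate
4 | 3-(pinacolboryl)but-2-en-1-ol, boron cis to CH2OH | C/C(B1OC(C)(C)C(C)(C)O1)=C/CO | intermediate
5 | 4-(tert-butyldimethylsilyloxy)butanal | O=CCCCO[Si](C)(C)C(C)(C)C | starting material
6 | nitromethane | C[N+](=O)[O-] | starting material
7 | rac-5-(tert-butyldimethylsilyloxy)-1-nitropentan-2-ol | OC(C[N+](=O)[O-])CCCO[Si](C)(C)C(C)(C)C | intermediate
8 | mesylate of 7 | CS(=O)(=O)OC(C[N+](=O)[O-])CCCO[Si](C)(C)C(C)(C)C | intermediate
9 | (E)-tert-butyldimethyl[(5-nitropent-4-en-1-yl)oxy]silane | [O-][N+](=O)/C=C/CCCO[Si](C)(C)C(C)(C)C | intermediate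
10 | (2Z,4R)-7-(tert-butyldimethylsilyloxy)-3-methyl-4-(nitromethyl)hept-2-en-1-ol | CC(C)(C)[Si](C)(C)OCCC[C@H](/C(C)=C\CO)C[N+](=O)[O-] | intermediate
11 | (4R,5Z)-allylic chloride | CC(C)(C)[Si](C)(C)OCCC[C@H](/C(C)=C\CCl)C[N+](=O)[O-] | intermediate
12 | (4R,5Z)-allyl pinacol boronate | CC(C)(C)[Si](C)(C)OCCC[C@H](/C(C)=C\CB1OC(C)(C)C(C)(C)O1)C[N+](=O)[O-] | intermediate
13 | but-3-en-2-one | CC(=O)C=C | starting material
14 | gamma-nitro ketone (Michael adduct, nitro carbon unassigned) | CC(C)(C)[Si](C)(C)OCCC[C@H](/C(C)=C\CB1OC(C)(C)C(C)(C)O1)C(CCC(C)=O)[N+](=O)[O-] | intermediate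
15 | cyclised pinacol borate of 16 | CC(C)(C)[Si](C)(C)OCCC[C@H]1C([N+](=O)[O-])CC[C@](C)(OB2OC(C)(C)C(C)(C)O2)[C@]1(C)C=C | intermediate
16 | (1S,2R,3R)-3-[3-(tert-butyldimethylsilyloxy)propyl]-1,2-dimethyl-4-nitro-2-vinylcyclohexan-1-ol | CC(C)(C)[Si](C)(C)OCCC[C@H]1C([N+](=O)[O-])CC[C@](C)(O)[C@]1(C)C=C | intermediate
17 | triethylsilyl ether of 16 | CC(C)(C)[Si](C)(C)OCCC[C@H]1C([N+](=O)[O-])CC[C@](C)(O[Si](CC)(CC)CC)[C@]1(C)C=C | intermediate
18 | sodium nitronate of 17 | CC(C)(C)[Si](C)(C)OCCC[C@H]1C(=[N+]([O-])[O-])CC[C@](C)(O[Si](CC)(CC)CC)[C@]1(C)C=C.[Na+] | intermediate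
19 | (2R,3R,4S)-2-[3-(tert-butyldimethylsilyloxy)propyl]-3,4-dimethyl-4-(triethylsilyloxy)-3-vinylcyclohexan-1-one | CC(C)(C)[Si](C)(C)OCCC[C@H]1C(=O)CC[C@](C)(O[Si](CC)(CC)CC)[C@]1(C)C=C | intermediate
20 | gem-dibromoalkene from 19 | CC(C)(C)[Si](C)(C)OCCC[C@H]1C(=C(Br)Br)CC[C@](C)(O[Si](CC)(CC)CC)[C@]1(C)C=C | intermediate
21 | (Z)-1-bromoethylidene compound (Br cis to the ring CH) | CC(C)(C)[Si](C)(C)OCCC[C@H]1/C(=C(/C)Br)CC[C@](C)(O[Si](CC)(CC)CC)[C@]1(C)C=C | intermediate
22 | prop-2-yn-1-ol | C#CCO | starting material
23 | (E)-alkenylalane, O-aluminated | C[Al](C)/C=C(\C)CO[Al](C)C | intermediate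
24 | (E)-3-iodo-2-methylprop-2-en-1-ol | I/C=C(\C)CO | intermediate
25 | (E)-3-iodo-2-methylprop-2-enal | I/C=C(\C)C=O | intermediate
26 | geranyl chloride | ClC/C=C(\C)CCC=C(C)C | starting material
27 | geranylbarium chloride | Cl[Ba]C/C=C(\C)CCC=C(C)C | intermediate
28 | rac-(1E,5E)-1-iodo-2,6,10-trimethylundeca-1,5,9-trien-3-ol | I/C=C(\C)C(O)C/C=C(\C)CCC=C(C)C | intermediate
29 | (1E,5E)-1-iodo-2,6,10-trimethylundeca-1,5,9-trien-3-one | I/C=C(\C)C(=O)C/C=C(\C)CCC=C(C)C | intermediate
30 | (3R,1E,5E)-1-iodo-2,6,10-trimethylundeca-1,5,9-trien-3-ol | I/C=C(\C)[C@H](O)C/C=C(\C)CCC=C(C)C | intermediate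
31 | tert-butyldimethylsilyl ether of 30 | I/C=C(\C)[C@H](O[Si](C)(C)C(C)(C)C)C/C=C(\C)CCC=C(C)C | intermediate
32 | B-alkyl-9-BBN borane from 21 | CC(C)(C)[Si](C)(C)OCCC[C@H]1/C(=C(/C)Br)CC[C@](C)(O[Si](CC)(CC)CC)[C@]1(C)CCB1C2CCCC1CCC2 | intermediate
33 | coupled alkenyl bromide, tris-silyl ether | CC(C)(C)[Si](C)(C)OCCC[C@H]1/C(=C(/C)Br)CC[C@](C)(O[Si](CC)(CC)CC)[C@]1(C)CC/C=C(\C)[C@H](O[Si](C)(C)C(C)(C)C)C/C=C(\C)CCC=C(C)C | intermediate
34 | alkenyllithium from 33 | CC(C)(C)[Si](C)(C)OCCC[C@H]1/C(=C(/C)[Li])CC[C@](C)(O[Si](CC)(CC)CC)[C@]1(C)CC/C=C(\C)[C@H](O[Si](C)(C)C(C)(C)C)C/C=C(\C)CCC=C(C)C | intermediate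
35 | tris-silylated enal (CHO cis to the ring CH) | CC(C)(C)[Si](C)(C)OCCC[C@H]1/C(=C(/C)C=O)CC[C@](C)(O[Si](CC)(CC)CC)[C@]1(C)CC/C=C(\C)[C@H](O[Si](C)(C)C(C)(C)C)C/C=C(\C)CCC=C(C)C | intermediate
36 | free triol | OCCC[C@H]1/C(=C(/C)C=O)CC[C@](C)(O)[C@]1(C)CC/C=C(\C)[C@H](O)C/C=C(\C)CCC=C(C)C | intermediate
37 | vinyl tetradecanoate | CCCCCCCCCCCCCC(=O)OC=C | starting material
38 | CNP0171467.2 | CCCCCCCCCCCCCC(=O)OCCC[C@H]1/C(=C(/C)C=O)CC[C@](C)(O)[C@]1(C)CC/C=C(\C)[C@H](O)C/C=C(\C)CCC=C(C)C | target

## Step count and risks

Total step count: 22.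
Longest linear sequence: 14 steps (steps 1, 2, 5 to 12 and 19 to 22).

**Risk 1, step 8.**
- The sequence may stall after the Michael addition, because the pinacol boronate may be too weak a Lewis acid to engage the methyl ketone.
- Prolonged heating could also erode facial selectivity through boat-like transition states.
- Fallback: it sets out from 14, isolated after the room-temperature stage. KHF2 in aqueous methanol should convert it to the potassium allyltrifluoroborate F1. BF3·OEt2 in CH2Cl2 at -78 °C should then release the far more Lewis acidic allyldifluoroborane, which should close the ring through the same closed chair at low temperature. After aqueous work-up the route is rejoined at 16.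

**Risk 2, step 11.**
- Olefination of the hindered ketone may be slow or incomplete.
- The phosphonium bromide by-products may cause loss of silyl groups.
- Any later weakness in site selection in step 12 compounds the problem.
- Fallback: it sets out from 19 and avoids the dibromide altogether. A boron-Wittig reaction with lithiated 1,1-bis(pinacolboryl)ethane (LiTMP, THF, -78 °C to rt) should give the tetrasubstituted alkenylboronate F2, with the bulky boryl group on the less hindered side, cis to the ring CH2. Bromodeboronation (Br2, 1 equiv, CH2Cl2, -78 °C; then NaOMe, MeOH) runs by anti addition and anti elimination, which is overall inversion. Bromine therefore ends cis to the ring stereocentre and methyl cis to the ring CH2. The route is rejoined at 21.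

**Risk 3, step 5.**
- The hindered alkenylboronate may undergo protodeboronation.
- The aliphatic nitroalkene may oligomerise under aqueous base.
- Facial selectivity may be poor.
- Fallback: it sets out from 3 and forms the bond on the other side of the stereocentre.
  - Alcohol 3 is protected (4-methoxybenzyl trichloroacetimidate, cat. camphorsulfonic acid) as the PMB ether F3.
  - Iodine-lithium exchange (t-BuLi, -78 °C) and addition-elimination on (E)-N,N-dimethyl-2-nitroethenamine should give the (1E,3Z)-nitrodiene F4 with retention.
  - Bis[3-(tert-butyldimethylsilyloxy)propyl]zinc F5 is made from allyl tert-butyldimethylsilyl ether by hydroboration with Et2BH and boron-zinc exchange with Et2Zn.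
  - Copper-catalysed asymmetric 1,4-addition of F5 (Cu(OTf)2, chiral phosphoramidite, toluene, -30 °C) should give the PMB ether F6.
  - DDQ in wet CH2Cl2 removes the PMB group and the route is rejoined at 10.

Further compounds
F1 | step 8 | potassium allyltrifluoroborate of nitro ketone 14 | CC(C)(C)[Si](C)(C)OCCC[C@H](/C(C)=C\C[B-](F)(F)F)C(CCC(C)=O)[N+](=O)[O-].[K+]
F2 | step 11 | tetrasubstituted alkenyl pinacol boronate (boron cis to the ring CH2) | CC(C)(C)[Si](C)(C)OCCC[C@H]1/C(=C(/B2OC(C)(C)C(C)(C)O2)C)CC[C@](C)(O[Si](CC)(CC)CC)[C@]1(C)C=C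
F3 | step 5 | (Z)-1-{[(3-iodobut-2-en-1-yl)oxy]methyl}-4-methoxybenzene | C/C(I)=C/COCc1ccc(OC)cc1
F4 | step 5 | (1E,3Z)-5-(4-methoxybenzyloxy)-3-methyl-1-nitropenta-1,3-diene | [O-][N+](=O)/C=C/C(C)=C\COCc1ccc(OC)cc1
F5 | step 5 | bis[3-(tert-butyldimethylsilyloxy)propyl]zinc | CC(C)(C)[Si](C)(C)OCCC[Zn]CCCO[Si](C)(C)C(C)(C)C
F6 | step 5 | 4-methoxybenzyl ether of 10 | CC(C)(C)[Si](C)(C)OCCC[C@H](/C(C)=C\COCc1ccc(OC)cc1)C[N+](=O)[O-]
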